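**Retrosynthetic overview**
- Last step: one fluoride treatment frees the C7 hydroxyl and the acid; the C9 carbinol comes from a C9 ketone by a C11‑hydroxyl‑directed 1,3‑anti reduction.
- C10–C11: reagent‑controlled syn boron aldol of an ethyl ketone (C1–C10) with an oxazolyl trienal (C11–C17).
- Key disconnection, the C9–O bond: the C9 carbonyl is made from the C8=C9 olefin of a pentenal‑derived allylic silyl ether by Wacker oxidation, run in the same flask as the Heck dienylation that forms C3–C4 (new palladium relay).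
- C6/C7: catalytic asymmetric anti‑crotylboration of (E)‑pent‑2‑enal; the trienal comes from three Wittig homologations of 2‑methyloxazole‑4‑carbaldehyde.
- Rings: the oxazole is the only ring and is bought intact; no ring is formed in the route.

Assumption: (E)‑3‑iodo‑2‑methylacrylic acid, (E)‑crotylboronic acid pinacol ester, 2‑methyloxazole‑4‑carbaldehyde and both formyl ylides are catalogue items. Atom labels C1–C17 are those of the target chain (C1 = CO2H, C17 = CH on the oxazole).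

**Step 1**
Reactants: 1 (E)‑pent‑2‑enal; 2 (E)‑crotylboronic acid pinacol ester
Product: 4 (3S,4R,5E)‑3‑methylocta‑1,5‑dien‑4‑ol, via homoallyl pinacol borate 3 (not isolated)
Conditions: (S)‑TRIP [(S)‑3,3'‑bis(2,4,6‑triisopropylphenyl)‑1,1'‑binaphthalene‑2,2'‑diyl hydrogen phosphate] (5 mol %), toluene, −30 °C; aq. NaHCO3 work‑up
Reagents that add atoms: none
Why: Chiral‑phosphoric‑acid‑catalysed crotylboration (1,2‑allylboration through a closed chair transition state): the E‑crotyl geometry gives the anti methyl/hydroxyl pair and the (S)‑catalyst directs addition to the Si face of the enal, setting C6 (S) and C7 (R).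

**Step 2**
Reactants: 4 (3S,4R,5E)‑3‑methylocta‑1,5‑dien‑4‑ol
Product: 5 tert‑butyl(dimethyl){[(3S,4R,5E)‑3‑methylocta‑1,5‑dien‑4‑yl]oxy}silane
Conditions: TBSOTf, 2,6‑lutidine, CH2Cl2, −78 → 0 °C
Reagents that add atoms: tert‑butyldimethylsilyl triflate, CC(C)(C)[Si](C)(C)OS(=O)(=O)C(F)(F)F
Why: Standard O‑silylation of a hindered secondary alcohol; the silyl ether later steers the Wacker regiochemistry, survives the boron aldol and falls to fluoride.

**Step 3**
Reactants: 6 (2E)‑3‑iodo‑2‑methylprop‑2‑enoic acid; 7 2‑(trimethylsilyl)ethanol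
Product: 8 2‑(trimethylsilyl)ethyl (2E)‑3‑iodo‑2‑methylprop‑2‑enoate
Conditions: DCC, 4‑(dimethylamino)pyridine (10 mol %), CH2Cl2, 0 °C → rt
Reagents that add atoms: none
Why: Steglich esterification; the ester is chosen so that it is cleaved by the same fluoride step that removes the silyl ether.

**Step 4**
Reactants: 5 tert‑butyl(dimethyl){[(3S,4R,5E)‑3‑methylocta‑1,5‑dien‑4‑yl]oxy}silane; 8 2‑(trimethylsilyl)ethyl (2E)‑3‑iodo‑2‑methylprop‑2‑enoate
Product: 10 2‑(trimethylsilyl)ethyl (2E,4E,6S,7R)‑7‑[(tert‑butyldimethylsilyl)oxy]‑2,6‑dimethyl‑9‑oxoundeca‑2,4‑dienoate, via Heck triene ester 9 (not isolated)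
Conditions: Pd(OAc)2 (5 mol %), AgOAc (1.3 equiv), DMF, 45 °C; then 1,4‑benzoquinone (1.5 equiv), aq. HBF4 (0.5 equiv), MeCN/H2O, rt
Reagents that add atoms: water, O
Why: Proposed new method: one charge of palladium serves two different cycles in one flask. First comes a ligand‑free Jeffery‑type Heck alkenylation (zerovalent/divalent palladium cycle): oxidative addition of 8, insertion of the only monosubstituted olefin of 5, and β‑hydride elimination towards C4 give the (2E,4E)‑dienoate 9, with iodide removed as AgI. After benzoquinone, HBF4 and water are added, the same metal, now held as divalent palladium, carries out a Wacker oxidation of the remaining internal olefin; water attacks C9 because the electron‑withdrawing allylic OTBS group at C7 disfavours positive charge at C8, so the C9–O bond is formed regioselectively, while the electron‑poor dienoate binds electrophilic palladium poorly and is left alone. The closest known reaction types are the Jeffery–Heck dienylation of terminal olefins and the Tsuji–Wacker oxidation of internal allylic ethers to β‑alkoxy ketones with Pd(OAc)2/benzoquinone/HBF4, which have not been run as a relay on one substrate. No stereocentre is formed and C6/C7 are untouched.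

**Step 5**
Reactants: 11 2‑methyl‑1,3‑oxazole‑4‑carbaldehyde; 12 2‑(triphenylphosphoranylidene)propanal
Product: 13 (2E)‑2‑methyl‑3‑(2‑methyl‑1,3‑oxazol‑4‑yl)prop‑2‑enal
Conditions: toluene, 90 °C
Reagents that add atoms: none
Why: Wittig olefination with a stabilised formyl ylide, which gives the E trisubstituted enal.

**Step 6**
Reactants: 13 (2E)‑2‑methyl‑3‑(2‑methyl‑1,3‑oxazol‑4‑yl)prop‑2‑enal; 14 (triphenylphosphoranylidene)acetaldehyde
Product: 15 (2E,4E)‑4‑methyl‑5‑(2‑methyl‑1,3‑oxazol‑4‑yl)penta‑2,4‑dienal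
Conditions: 14 (1.1 equiv, added slowly), toluene, 80 °C
Reagents that add atoms: none
Why: Wittig two‑carbon homologation with a stabilised ylide (E‑selective); slow addition limits a second homologation of the product.

**Step 7**
Reactants: 15 (2E,4E)‑4‑methyl‑5‑(2‑methyl‑1,3‑oxazol‑4‑yl)penta‑2,4‑dienal; 12 2‑(triphenylphosphoranylidene)propanal
Product: 16 (2E,4E,6E)‑2,6‑dimethyl‑7‑(2‑methyl‑1,3‑oxazol‑4‑yl)hepta‑2,4,6‑trienal
Conditions: toluene, 90 °C
Reagents that add atoms: none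
Why: Wittig olefination with the α‑methyl formyl ylide gives the E‑configured α‑methyl enal terminus and does not react further.

**Step 8**
Reactants: 10 2‑(trimethylsilyl)ethyl (2E,4E,6S,7R)‑7‑[(tert‑butyldimethylsilyl)oxy]‑2,6‑dimethyl‑9‑oxoundeca‑2,4‑dienoate; 16 (2E,4E,6E)‑2,6‑dimethyl‑7‑(2‑methyl‑1,3‑oxazol‑4‑yl)hepta‑2,4,6‑trienal
Product: 19 2‑(trimethylsilyl)ethyl (2E,4E,6S,7R,10R,11R,12E,14E,16E)‑7‑[(tert‑butyldimethylsilyl)oxy]‑11‑hydroxy‑2,6,10,12,16‑pentamethyl‑17‑(2‑methyl‑1,3‑oxazol‑4‑yl)‑9‑oxoheptadeca‑2,4,12,14,16‑pentaenoate, via Z‑enol borinate 17 (not isolated), via boron aldolate 18 (not isolated)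
Conditions: (+)‑Ipc2BOTf [(+)‑diisopinocampheylboron triflate, from (−)‑α‑pinene] (1.5 equiv), i‑Pr2NEt, CH2Cl2, −78 °C; then 16, −78 → −20 °C; MeOH, pH 7 buffer, 30 % H2O2, 0 °C
Reagents that add atoms: none
Why: Paterson boron aldol: the bulky boron triflate/amine pair enolises the less hindered ethyl side to the Z‑enol borinate, the chair transition state gives the 10,11‑syn pair, and the Ipc ligands direct addition to the Re face of 16, setting C10 and C11.

**Step 9**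
Reactants: 19 (the aldol adduct of step 8)
Product: 20 2‑(trimethylsilyl)ethyl (2E,4E,6S,7R,9S,10S,11R,12E,14E,16E)‑7‑[(tert‑butyldimethylsilyl)oxy]‑9,11‑dihydroxy‑2,6,10,12,16‑pentamethyl‑17‑(2‑methyl‑1,3‑oxazol‑4‑yl)heptadeca‑2,4,12,14,16‑pentaenoate
Conditions: Me4NBH(OAc)3 (6 equiv), MeCN/AcOH (3:1), −30 → −20 °C; aq. Rochelle salt/NaHCO3
Reagents that add atoms: none
Why: Evans–Saksena reduction: the C11 hydroxyl exchanges onto boron and delivers hydride intramolecularly through a chair transition state, giving the 9,11‑anti diol and setting C9 (S); the silylated C7 oxygen cannot compete as a director.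

**Step 10**
Reactants: 20 (the diol of step 9)
Product: 21 (2E,4E,6S,7R,9S,10S,11R,12E,14E,16E)‑7,9,11‑trihydroxy‑2,6,10,12,16‑pentamethyl‑17‑(2‑methyl‑1,3‑oxazol‑4‑yl)heptadeca‑2,4,12,14,16‑pentaenoic acid
Conditions: Bu4NF (5 equiv), THF, 0 °C → rt; then cold dilute aq. HCl to pH 4
Reagents that add atoms: none
Why: Fluoride‑induced cleavage of the TBS ether and fragmentation of the 2‑(trimethylsilyl)ethyl ester in one operation; no stereocentre or olefin is touched and the acid‑labile trienyl carbinol never meets strong acid.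

**Compound list**
1 | (E)‑pent‑2‑enal | CC/C=C/C=O | starting material
2 | (E)‑crotylboronic acid pinacol ester | C/C=C/CB1OC(C)(C)C(C)(C)O1 | starting material
3 | (3S,4R,5E)‑3‑methylocta‑1,5‑dien‑4‑yl pinacol borate | CC/C=C/[C@@H](OB1OC(C)(C)C(C)(C)O1)[C@@H](C)C=C | intermediate (not isolated)
4 | (3S,4R,5E)‑3‑methylocta‑1,5‑dien‑4‑ol | CC/C=C/[C@@H](O)[C@@H](C)C=C | intermediate
5 | tert‑butyl(dimethyl){[(3S,4R,5E)‑3‑methylocta‑1,5‑dien‑4‑yl]oxy}silane | CC/C=C/[C@@H](O[Si](C)(C)C(C)(C)C)[C@@H](C)C=C | intermediate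
6 | (2E)‑3‑iodo‑2‑methylprop‑2‑enoic acid | C/C(=C\I)C(=O)O | starting material
7 | 2‑(trimethylsilyl)ethanol | C[Si](C)(C)CCO | starting material
8 | 2‑(trimethylsilyl)ethyl (2E)‑3‑iodo‑2‑methylprop‑2‑enoate | C/C(=C\I)C(=O)OCC[Si](C)(C)C | intermediate
9 | 2‑(trimethylsilyl)ethyl (2E,4E,6S,7R,8E)‑7‑[(tert‑butyldimethylsilyl)oxy]‑2,6‑dimethylundeca‑2,4,8‑trienoate | CC/C=C/[C@@H](O[Si](C)(C)C(C)(C)C)[C@@H](C)/C=C/C=C(\C)C(=O)OCC[Si](C)(C)C | intermediate (not isolated)
10 | 2‑(trimethylsilyl)ethyl (2E,4E,6S,7R)‑7‑[(tert‑butyldimethylsilyl)oxy]‑2,6‑dimethyl‑9‑oxoundeca‑2,4‑dienoate | CCC(=O)C[C@@H](O[Si](C)(C)C(C)(C)C)[C@@H](C)/C=C/C=C(\C)C(=O)OCC[Si](C)(C)C | intermediate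
11 | 2‑methyl‑1,3‑oxazole‑4‑carbaldehyde | Cc1nc(C=O)co1 | starting material
12 | 2‑(triphenylphosphoranylidene)propanal | CC(C=O)=P(c1ccccc1)(c1ccccc1)c1ccccc1 | starting material
13 | (2E)‑2‑methyl‑3‑(2‑methyl‑1,3‑oxazol‑4‑yl)prop‑2‑enal | C/C(C=O)=C\c1coc(C)n1 | intermediate
14 | (triphenylphosphoranylidene)acetaldehyde | O=CC=P(c1ccccc1)(c1ccccc1)c1ccccc1 | starting material
15 | (2E,4E)‑4‑methyl‑5‑(2‑methyl‑1,3‑oxazol‑4‑yl)penta‑2,4‑dienal | O=C/C=C/C(C)=C/c1coc(C)n1 | intermediate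
16 | (2E,4E,6E)‑2,6‑dimethyl‑7‑(2‑methyl‑1,3‑oxazol‑4‑yl)hepta‑2,4,6‑trienal | O=C/C(C)=C/C=C/C(C)=C/c1coc(C)n1 | intermediate
17 | (9Z)‑enol diisopinocampheylborinate of 10 [C9–O–B(Ipc)2, C9=C10 Z] | C/C=C(\OB([C@H]1C[C@H]2C[C@@H]([C@@H]1C)C2(C)C)[C@H]1C[C@H]2C[C@@H]([C@@H]1C)C2(C)C)C[C@@H](O[Si](C)(C)C(C)(C)C)[C@@H](C)/C=C/C=C(\C)C(=O)OCC[Si](C)(C)C | intermediate (not isolated)
18 | C11 O‑diisopinocampheylboron aldolate of 19 | CC(/C=C/C=C(\C)[C@H](OB([C@H]1C[C@H]2C[C@@H]([C@@H]1C)C2(C)C)[C@H]1C[C@H]2C[C@@H]([C@@H]1C)C2(C)C)[C@@H](C)C(=O)C[C@@H](O[Si](C)(C)C(C)(C)C)[C@@H](C)/C=C/C=C(\C)C(=O)OCC[Si](C)(C)C)=C\c1coc(C)n1 | intermediate (not isolated)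
19 | 2‑(trimethylsilyl)ethyl (2E,4E,6S,7R,10R,11R,12E,14E,16E)‑7‑[(tert‑butyldimethylsilyl)oxy]‑11‑hydroxy‑2,6,10,12,16‑pentamethyl‑17‑(2‑methyl‑1,3‑oxazol‑4‑yl)‑9‑oxoheptadeca‑2,4,12,14,16‑pentaenoate | CC(/C=C/C=C(\C)[C@H](O)[C@@H](C)C(=O)C[C@@H](O[Si](C)(C)C(C)(C)C)[C@@H](C)/C=C/C=C(\C)C(=O)OCC[Si](C)(C)C)=C\c1coc(C)n1 | intermediate
20 | 2‑(trimethylsilyl)ethyl (2E,4E,6S,7R,9S,10S,11R,12E,14E,16E)‑7‑[(tert‑butyldimethylsilyl)oxy]‑9,11‑dihydroxy‑2,6,10,12,16‑pentamethyl‑17‑(2‑methyl‑1,3‑oxazol‑4‑yl)heptadeca‑2,4,12,14,16‑pentaenoate | CC(/C=C/C=C(\C)[C@H](O)[C@@H](C)[C@@H](O)C[C@@H](O[Si](C)(C)C(C)(C)C)[C@@H](C)/C=C/C=C(\C)C(=O)OCC[Si](C)(C)C)=C\c1coc(C)n1 | intermediate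
21 | (2E,4E,6S,7R,9S,10S,11R,12E,14E,16E)‑7,9,11‑trihydroxy‑2,6,10,12,16‑pentamethyl‑17‑(2‑methyl‑1,3‑oxazol‑4‑yl)heptadeca‑2,4,12,14,16‑pentaenoic acid | CC(/C=C/C=C(\C)[C@H](O)[C@@H](C)[C@@H](O)C[C@@H](O)[C@@H](C)/C=C/C=C(\C)C(=O)O)=C\c1coc(C)n1 | target

**Step count and risks**
Total steps: 10. Longest linear sequence: 6 (steps 1, 2, 4, 8, 9, 10 from (E)‑pent‑2‑enal; the oxazole branch, steps 5, 6, 7, 8, 9, 10, is equally long).

Step 4 (the proposed palladium relay). The risk is the hand‑over of the Heck catalyst to the Wacker cycle in the presence of silver salts, and the regiochemistry with a silyl ether as the only control element. The fallback uses known chemistry, sets out from 5 (with 8) and comes back at 10. The relay is given up and the two palladium reactions are run separately: a Jeffery–Heck coupling of 5 and 8 (Pd(OAc)2, Bu4NCl, K2CO3, DMF, 40 °C) with isolation of triene ester 9, then a Wacker oxidation of pure 9 with a fresh charge of Pd(OAc)2, benzoquinone and HBF4 in DMA/MeCN/H2O, the established conditions for internal allylic ethers. This fallback makes no compound outside the list (F0).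

Step 8 (syn aldol). The risks are the ethyl‑side selectivity of enolisation, the sense and level of facial control by the Ipc ligands (to be confirmed by Mosher analysis on the first run, switching to the antipodal reagent if needed), and the low electrophilicity of the long, conjugated trienal 16. The fallback sets out from 10 (side inputs 6 and 13) and comes back at 20. Acid 6 is reduced with LiAlH4 to (2E)‑3‑iodo‑2‑methylprop‑2‑en‑1‑ol F1 and oxidised with MnO2 to (2E)‑3‑iodo‑2‑methylprop‑2‑enal F2, a small and reactive α‑methyl enal of the type for which the Ipc‑boron aldol is best precedented. The same aldol of 10 with F2 gives the vinyl iodide aldol 2‑(trimethylsilyl)ethyl (2E,4E,6S,7R,10R,11R,12E)‑7‑[(tert‑butyldimethylsilyl)oxy]‑11‑hydroxy‑13‑iodo‑2,6,10,12‑tetramethyl‑9‑oxotrideca‑2,4,12‑trienoate F3, and Evans–Saksena reduction gives the corresponding (9S,10S,11R)‑9,11‑diol F4. Enal 13 is converted with CrCl2/Bu3SnCHBr2/LiI into tributyl[(1E,3E)‑3‑methyl‑4‑(2‑methyl‑1,3‑oxazol‑4‑yl)buta‑1,3‑dien‑1‑yl]stannane F5. Stille coupling of F4 with F5 (PdCl2(MeCN)2, DMF) closes the C13–C14 bond and gives 20.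

Step 9 (directed reduction). The risk is ionisation or transposition of the trienyl allylic alcohol in acetic acid. The fallback sets out from 19 and comes back at 21. An Evans–Tishchenko reduction under neutral conditions (SmI2 0.3 equiv, acetaldehyde, THF, −10 °C) delivers hydride to C9 from the C11 hemiacetal and gives the 1,3‑anti monoester, the 11‑acetate of 20 F6. Bu4NF then removes the silyl ether and the silylethyl ester to give the 11‑O‑acetyl derivative of the target acid F7, and LiOH in THF/H2O cleaves the acetate to give 21.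

**Further compounds**
F0 | step 4 | none | none
F1 | step 8 | (2E)‑3‑iodo‑2‑methylprop‑2‑en‑1‑ol | C/C(CO)=C\I
F2 | step 8 | (2E)‑3‑iodo‑2‑methylprop‑2‑enal | C/C(C=O)=C\I
F3 | step 8 | 2‑(trimethylsilyl)ethyl (2E,4E,6S,7R,10R,11R,12E)‑7‑[(tert‑butyldimethylsilyl)oxy]‑11‑hydroxy‑13‑iodo‑2,6,10,12‑tetramethyl‑9‑oxotrideca‑2,4,12‑trienoate | I/C=C(\C)[C@H](O)[C@@H](C)C(=O)C[C@@H](O[Si](C)(C)C(C)(C)C)[C@@H](C)/C=C/C=C(\C)C(=O)OCC[Si](C)(C)C
F4 | step 8 | 2‑(trimethylsilyl)ethyl (2E,4E,6S,7R,9S,10S,11R,12E)‑7‑[(tert‑butyldimethylsilyl)oxy]‑9,11‑dihydroxy‑13‑iodo‑2,6,10,12‑tetramethyltrideca‑2,4,12‑trienoate | I/C=C(\C)[C@H](O)[C@@H](C)[C@@H](O)C[C@@H](O[Si](C)(C)C(C)(C)C)[C@@H](C)/C=C/C=C(\C)C(=O)OCC[Si](C)(C)C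
F5 | step 8 | tributyl[(1E,3E)‑3‑methyl‑4‑(2‑methyl‑1,3‑oxazol‑4‑yl)buta‑1,3‑dien‑1‑yl]stannane | CCCC[Sn](CCCC)(CCCC)/C=C/C(C)=C/c1coc(C)n1
F6 | step 9 | 2‑(trimethylsilyl)ethyl (2E,4E,6S,7R,9S,10S,11R,12E,14E,16E)‑11‑(acetyloxy)‑7‑[(tert‑butyldimethylsilyl)oxy]‑9‑hydroxy‑2,6,10,12,16‑pentamethyl‑17‑(2‑methyl‑1,3‑oxazol‑4‑yl)heptadeca‑2,4,12,14,16‑pentaenoate | CC(/C=C/C=C(\C)[C@H](OC(C)=O)[C@@H](C)[C@@H](O)C[C@@H](O[Si](C)(C)C(C)(C)C)[C@@H](C)/C=C/C=C(\C)C(=O)OCC[Si](C)(C)C)=C\c1coc(C)n1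
F7 | step 9 | (2E,4E,6S,7R,9S,10S,11R,12E,14E,16E)‑11‑(acetyloxy)‑7,9‑dihydroxy‑2,6,10,12,16‑pentamethyl‑17‑(2‑methyl‑1,3‑oxazol‑4‑yl)heptadeca‑2,4,12,14,16‑pentaenoic acid | CC(/C=C/C=C(\C)[C@H](OC(C)=O)[C@@H](C)[C@@H](O)C[C@@H](O)[C@@H](C)/C=C/C=C(\C)C(=O)O)=C\c1coc(C)n1
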